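**Retrosynthetic overview** (eudesmane numbering: ring A = C1–C5 + C10 with O at C3, methyl at C4, angular methyl at C10; ring B = C5–C10 with acrylate at C7, acetate at C8)
- Target ⇐ acylation of the C3 and C8 alcohols ⇐ two hydride reductions from the α-face (anti to the C10 methyl) of a 3,8-diketone ⇐ C7 acrylate built on a C7=C8 silyl enol ether (Mukaiyama aldol with methyl bromopyruvate, zinc β-elimination, C7 equilibration).
- Ring B ⇐ one palladium-catalysed, enantioselective dearomative [4+2] annulation of 3-bromo-2,4-dimethylphenol with a 2-silyloxybutadiene: C5–C6 by Heck insertion, C9–C10 by allylic alkylation at the phenol para carbon. The extra C1=C2 bond of the dienone is removed by hydrogenation.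
- Enabling feature: in ring A the oxygen at C3 is para to the quaternary C10 and meta to the ring-fusion carbon C5, with the C4=C5 alkene between them. Ring A is therefore a para-dearomatized 2,4-dimethylphenol whose C5 can carry bromide and whose C10 is the nucleophilic para carbon.
- Ring order: ring A is bought as the arene; ring B is closed in the key step, which also sets C10. C3, C7 and C8 follow from C10 by substrate control.

Key step: step 3

Remark on the chemistry: the sense of induction of the chiral ligand in step 3 cannot be predicted on paper. The ligand enantiomer is to be chosen by screening so that (4aS)-6 results; 1, 4 and 8 are taken as purchasable.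

Step 1
Reactants: 1 3-bromo-2,4-dimethylaniline
Product: 3 3-bromo-2,4-dimethylphenol, via diazonium hydrogensulfate 2 (not isolated)
Conditions: NaNO2, 30% aq H2SO4, 0 °C; then added to boiling 30% aq H2SO4
Reagents that add atoms: water, O (phenol oxygen); for the not isolated 2 also sodium nitrite, [Na+].[O-]N=O, and sulfuric acid, OS(=O)(=O)O
Why: Diazotization followed by hydrolytic dediazoniation is a standard exchange of NH2 for OH that leaves the aryl bromide untouched; no stereocenter is formed.

Step 2
Reactants: 4 but-3-en-2-one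
Product: 5 2-[tri(propan-2-yl)silyloxy]buta-1,3-diene
Conditions: TIPSOTf, Et3N, CH2Cl2, 0 °C to rt
Reagents that add atoms: triisopropylsilyl trifluoromethanesulfonate, CC(C)[Si](OS(=O)(=O)C(F)(F)F)(C(C)C)C(C)C
Why: Soft enolization of the methyl ketone with a silyl triflate and an amine (silyl enol ether formation) gives the 2-silyloxydiene directly, and the bulky silyl group should make it stable to base and heat in step 3; no stereocenter.

Step 3
Reactants: 3 3-bromo-2,4-dimethylphenol; 5 2-[tri(propan-2-yl)silyloxy]buta-1,3-diene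
Product: 6 (4aS)-1,4a-dimethyl-6-[tri(propan-2-yl)silyloxy]-5,8-dihydronaphthalen-2(4aH)-one
Conditions: Pd2(dba)3 (2.5 mol %), chiral BINOL-derived phosphoramidite ligand (6 mol %), K3PO4 (2 equiv), 5 (2.5 equiv), 1,4-dioxane, 90 °C
Reagents that add atoms: none
Why: Proposed new method: zerovalent palladium should add oxidatively into the C5–Br bond of the phenoxide of 3, the aryl group should then insert the unsubstituted vinyl group of 5 at its terminal CH2 (C5–C6 bond, Heck step), and the resulting π-allylpalladium unit over C7–C8–C9 should be attacked at C9 by the para carbon C10 of the phenoxide (C9–C10 bond, Tsuji–Trost step) with loss of aromaticity. The closest known reaction types are the palladium-catalysed annulation of 1,3-dienes by aryl halides that carry a nucleophile and the palladium-catalysed intramolecular allylic dearomatization of phenols at the para carbon; their merger on a meta-bromophenol, with the arene carbon next to the C–Pd bond as the nucleophile, has not been shown. Ring B closes by 6-endo attack on the distal allyl terminus (attack at C7 would give a four-membered ring), which requires the anti π-allyl isomer; the silyloxy group on the central allyl carbon C8 disfavours the syn isomer and π–σ–π exchange supplies the reactive one, so the C7=C8 bond is delivered as a regiodefined silyl enol ether. The only new stereocenter, quaternary C10, is controlled by the chiral ligand, which has to distinguish the two faces of the planar phenoxide in the C–C bond-forming step. The step needs insertion at the vinyl rather than the enol ether alkene (secured by the lower reactivity of the electron-rich 1,1-disubstituted silyl enol ether towards arylpalladium), and C-alkylation at C10 rather than at oxygen or at the ortho carbon C4 (O-attack is geometrically impossible from the meta tether; C4 is flanked by the oxygen and C5 and would give the less stable linear dienone). K3PO4 takes up HBr and keeps the phenol ionized.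

Step 4
Reactants: 6 (4aS)-1,4a-dimethyl-6-[tri(propan-2-yl)silyloxy]-5,8-dihydronaphthalen-2(4aH)-one
Product: 7 (4aR)-1,4a-dimethyl-6-[tri(propan-2-yl)silyloxy]-4,4a,5,8-tetrahydronaphthalen-2(3H)-one
Conditions: H2 (1 atm), RhCl(PPh3)3 (5 mol %), benzene–EtOH, rt
Reagents that add atoms: none
Why: Homogeneous hydrogenation with RhCl(PPh3)3 discriminates by substitution, so the cis-disubstituted C1=C2 bond of the cross-conjugated dienone should be saturated while the tetrasubstituted C4=C5 enone bond and the trisubstituted silyl enol ether remain, as in the known 1,2-selective hydrogenation of 1,4-dien-3-ones; no new stereocenter (the descriptor at C10 changes only by priority).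

Step 5
Reactants: 7 (4aR)-1,4a-dimethyl-6-[tri(propan-2-yl)silyloxy]-4,4a,5,8-tetrahydronaphthalen-2(3H)-one; 8 methyl 3-bromo-2-oxopropanoate
Product: 9 methyl 3-bromo-2-[(4aR)-4a,8-dimethyl-3,7-dioxo-1,2,3,4,4a,5,6,7-octahydronaphthalen-2-yl]-2-hydroxypropanoate (mixture of diastereomers at ring C2 = C7 and at the carbinol carbon C11)
Conditions: TiCl4 (1.1 equiv), CH2Cl2, −78 to −40 °C; aq NaHCO3
Reagents that add atoms: none
Why: Mukaiyama aldol addition of the regiodefined C7=C8 silyl enol ether to the highly electrophilic ketone carbonyl of the α-keto ester should form the C7–C11 bond with all carbons of the acrylate in place; attack is expected mainly on the α-face, but the configurations at C7 and C11 are irrelevant because C11 becomes sp2 and C7 is equilibrated in step 6.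

Step 6
Reactants: 9 methyl 3-bromo-2-[(4aR)-4a,8-dimethyl-3,7-dioxo-1,2,3,4,4a,5,6,7-octahydronaphthalen-2-yl]-2-hydroxypropanoate
Product: 11 methyl 2-[(2R,4aR)-4a,8-dimethyl-3,7-dioxo-1,2,3,4,4a,5,6,7-octahydronaphthalen-2-yl]prop-2-enoate, via C7-epimeric keto acrylate 10 (not isolated)
Conditions: activated Zn, NaI (20 mol %), EtOH–AcOH (20:1), 50 °C; then DBU (10 mol %), CH2Cl2, 0 °C
Reagents that add atoms: none
Why: Reductive β-elimination of the bromohydrin by zinc (Boord-type olefin synthesis) can only give the C11=C13 alkene, and base-mediated enolization of the C8 ketone should then funnel both C7 epimers into the equatorial 7β isomer, which is both the thermodynamic product and the product of enolate protonation on the α-face anti to the C10 methyl.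

Step 7
Reactants: 11 methyl 2-[(2R,4aR)-4a,8-dimethyl-3,7-dioxo-1,2,3,4,4a,5,6,7-octahydronaphthalen-2-yl]prop-2-enoate
Product: 12 methyl 2-[(2R,3R,4aR)-3-hydroxy-4a,8-dimethyl-7-oxo-1,2,3,4,4a,5,6,7-octahydronaphthalen-2-yl]prop-2-enoate
Conditions: NaBH4, MeOH–CH2Cl2 (1:1), −78 °C; acetone, then pH 7 buffer
Reagents that add atoms: none
Why: NaBH4 at −78 °C reduces a saturated ketone much faster than a hindered tetrasubstituted enone (known chemoselective carbonyl reduction), and hydride should reach C8 from the α-face because axial attack on the β-face is blocked by the syn-axial C10 methyl, giving the axial 8β alcohol cis to the C7 side chain.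

Step 8
Reactants: 12 methyl 2-[(2R,3R,4aR)-3-hydroxy-4a,8-dimethyl-7-oxo-1,2,3,4,4a,5,6,7-octahydronaphthalen-2-yl]prop-2-enoate
Product: 13 methyl 2-[(2R,3R,4aR)-3-acetyloxy-4a,8-dimethyl-7-oxo-1,2,3,4,4a,5,6,7-octahydronaphthalen-2-yl]prop-2-enoate
Conditions: Ac2O, pyridine, DMAP (cat.), CH2Cl2, 0 °C to rt
Reagents that add atoms: acetic anhydride, CC(=O)OC(C)=O
Why: DMAP-catalysed acylation should esterify the hindered axial alcohol before it can lactonize onto the neighbouring methyl ester; no stereocenter is touched.

Step 9
Reactants: 13 methyl 2-[(2R,3R,4aR)-3-acetyloxy-4a,8-dimethyl-7-oxo-1,2,3,4,4a,5,6,7-octahydronaphthalen-2-yl]prop-2-enoate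
Product: 14 methyl 2-[(2R,3R,4aR,7S)-3-acetyloxy-7-hydroxy-4a,8-dimethyl-1,2,3,4,4a,5,6,7-octahydronaphthalen-2-yl]prop-2-enoate
Conditions: NaBH4, CeCl3·7H2O, MeOH, −78 °C
Reagents that add atoms: none
Why: Luche reduction should give clean 1,2-reduction of the enone without touching the acrylate or the esters, and hydride should add to C3 from the α-face (axial attack anti to the C10 methyl), as in 3-oxo-4-ene decalins, to give the pseudo-equatorial 3β allylic alcohol.

Step 10
Reactants: 14 methyl 2-[(2R,3R,4aR,7S)-3-acetyloxy-7-hydroxy-4a,8-dimethyl-1,2,3,4,4a,5,6,7-octahydronaphthalen-2-yl]prop-2-enoate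
Product: 15 methyl 2-[(2R,3R,4aR,7S)-3-acetyloxy-4a,8-dimethyl-7-propanoyloxy-1,2,3,4,4a,5,6,7-octahydronaphthalen-2-yl]prop-2-enoate (CNP0198123.1)
Conditions: (EtCO)2O, Et3N, DMAP (cat.), CH2Cl2, 0 °C
Reagents that add atoms: propanoic anhydride, CCC(=O)OC(=O)CC
Why: DMAP-catalysed acylation of the secondary allylic alcohol proceeds with retention at C3 and should complete the target.

**Compound list**
1 | 3-bromo-2,4-dimethylaniline | Nc1ccc(C)c(Br)c1C | starting material
2 | 3-bromo-2,4-dimethylbenzenediazonium hydrogensulfate | Cc1ccc([N+]#N)c(C)c1Br.OS(=O)(=O)[O-] | intermediate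
3 | 3-bromo-2,4-dimethylphenol | Oc1ccc(C)c(Br)c1C | intermediate
4 | but-3-en-2-one | CC(=O)C=C | starting material
5 | 2-[tri(propan-2-yl)silyloxy]buta-1,3-diene | C=CC(=C)O[Si](C(C)C)(C(C)C)C(C)C | intermediate
6 | (4aS)-1,4a-dimethyl-6-[tri(propan-2-yl)silyloxy]-5,8-dihydronaphthalen-2(4aH)-one | C1=C(O[Si](C(C)C)(C(C)C)C(C)C)C[C@@]2(C)C=CC(=O)C(C)=C2C1 | intermediate
7 | (4aR)-1,4a-dimethyl-6-[tri(propan-2-yl)silyloxy]-4,4a,5,8-tetrahydronaphthalen-2(3H)-one | C1=C(O[Si](C(C)C)(C(C)C)C(C)C)C[C@@]2(C)CCC(=O)C(C)=C2C1 | intermediate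
8 | methyl 3-bromo-2-oxopropanoate | COC(=O)C(=O)CBr | starting material
9 | methyl 3-bromo-2-[(4aR)-4a,8-dimethyl-3,7-dioxo-1,2,3,4,4a,5,6,7-octahydronaphthalen-2-yl]-2-hydroxypropanoate (diastereomer mixture at C7 and C11) | COC(=O)C(O)(CBr)C1CC2=C(C)C(=O)CC[C@]2(C)CC1=O | intermediate
10 | methyl 2-[(2S,4aR)-4a,8-dimethyl-3,7-dioxo-1,2,3,4,4a,5,6,7-octahydronaphthalen-2-yl]prop-2-enoate | C=C(C(=O)OC)[C@@H]1CC2=C(C)C(=O)CC[C@]2(C)CC1=O | intermediate
11 | methyl 2-[(2R,4aR)-4a,8-dimethyl-3,7-dioxo-1,2,3,4,4a,5,6,7-octahydronaphthalen-2-yl]prop-2-enoate | C=C(C(=O)OC)[C@H]1CC2=C(C)C(=O)CC[C@]2(C)CC1=O | intermediate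
12 | methyl 2-[(2R,3R,4aR)-3-hydroxy-4a,8-dimethyl-7-oxo-1,2,3,4,4a,5,6,7-octahydronaphthalen-2-yl]prop-2-enoate | C=C(C(=O)OC)[C@H]1CC2=C(C)C(=O)CC[C@]2(C)C[C@H]1O | intermediate
13 | methyl 2-[(2R,3R,4aR)-3-acetyloxy-4a,8-dimethyl-7-oxo-1,2,3,4,4a,5,6,7-octahydronaphthalen-2-yl]prop-2-enoate | C=C(C(=O)OC)[C@H]1CC2=C(C)C(=O)CC[C@]2(C)C[C@H]1OC(C)=O | intermediate
14 | methyl 2-[(2R,3R,4aR,7S)-3-acetyloxy-7-hydroxy-4a,8-dimethyl-1,2,3,4,4a,5,6,7-octahydronaphthalen-2-yl]prop-2-enoate | C=C(C(=O)OC)[C@H]1CC2=C(C)[C@@H](O)CC[C@]2(C)C[C@H]1OC(C)=O | intermediate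
15 | methyl 2-[(2R,3R,4aR,7S)-3-acetyloxy-4a,8-dimethyl-7-propanoyloxy-1,2,3,4,4a,5,6,7-octahydronaphthalen-2-yl]prop-2-enoate | C=C(C(=O)OC)[C@H]1CC2=C(C)[C@@H](OC(=O)CC)CC[C@]2(C)C[C@H]1OC(C)=O | target

**Step count:** 10 steps in total. Longest linear sequence: 9 steps (1, 3, 4, 5, 6, 7, 8, 9, 10); step 2 is a one-step branch.

**Steps most likely to fail**

Step 3 (proposed new method). The allylpalladium intermediate may undergo β-hydride elimination to an aryl diene instead of closing ring B. C-alkylation may also occur at the ortho carbon C4, and the facial discrimination of the phenoxide may be poor. The fallback uses known chemistry, sets out from 3 and comes back at 6. Heck arylation of 1-chlorobut-3-en-2-ol with 3 (Pd(OAc)2, Bu4NCl, NaHCO3, DMF, 80 °C; the allylic alcohol ends as the ketone) should give 1-chloro-4-(3-hydroxy-2,6-dimethylphenyl)butan-2-one F1, which already holds the C5–C6 bond. K2CO3 in DMF at high dilution should then close ring B by intramolecular C-alkylation of the phenoxide at its para carbon (classical alkylative dearomatization, C9–C10 bond) to racemic 1,4a-dimethyl-4a,5,7,8-tetrahydronaphthalene-2,6-dione F2. TIPSOTf and Et3N should enolize the C8 ketone towards the unhindered C7, and preparative chromatography on a chiral stationary phase would deliver 6 and leave the unwanted (4aR)-enantiomer F3.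

Step 6. Zinc insertion into the unactivated primary C–Br bond may be slow, the β-hydroxy ketone may cleave by retro-aldol reaction, and the new double bond may migrate into conjugation with the C8 ketone during the C7 equilibration. The fallback sets out from 7 and comes back at 11, replacing steps 5 and 6. NBS in THF at −78 °C should convert the silyl enol ether into (4aR)-7-bromo-1,4a-dimethyl-3,4,4a,5,7,8-hexahydronaphthalene-2,6-dione F4. Displacement of the bromide by the sodium salt of trimethyl phosphonoacetate (NaH, THF) should give methyl 2-(dimethoxyphosphoryl)-2-[(4aR)-4a,8-dimethyl-3,7-dioxo-1,2,3,4,4a,5,6,7-octahydronaphthalen-2-yl]acetate F5. Horner–Wadsworth–Emmons methylenation with aqueous formaldehyde and K2CO3 should then give 11, with C7 equilibrated under the same mildly basic conditions.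

Step 7. The new 8β alkoxide or alcohol may lactonize onto the cis methyl ester, and the C3 enone may be partly reduced. The fallback sets out from 11 and comes back at 13. The reduction is run as in step 7 and the crude product is lactonized on purpose with TsOH (cat.) to the cis-fused α-methylene lactone 3-oxoeudesma-4,11(13)-dien-8β,12-olide F6, which can be purified. LiOH (1 equiv) in aqueous THF should open it to the lithium salt of the 8β-hydroxy acid F7. After drying, MeI in DMF should alkylate the carboxylate to 12 under neutral conditions, and Ac2O, Et3N and DMAP added to the same flask should give 13 before the lactone can re-form.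

**Further compounds**
F1 | step 3 | 1-chloro-4-(3-hydroxy-2,6-dimethylphenyl)butan-2-one | O=C(CCl)CCc1c(C)ccc(O)c1C
F2 | step 3 | racemic 1,4a-dimethyl-4a,5,7,8-tetrahydronaphthalene-2,6-dione | CC1=C2CCC(=O)CC2(C)C=CC1=O
F3 | step 3 | (4aR)-1,4a-dimethyl-6-[tri(propan-2-yl)silyloxy]-5,8-dihydronaphthalen-2(4aH)-one | C1=C(O[Si](C(C)C)(C(C)C)C(C)C)C[C@]2(C)C=CC(=O)C(C)=C2C1
F4 | step 6 | (4aR)-7-bromo-1,4a-dimethyl-3,4,4a,5,7,8-hexahydronaphthalene-2,6-dione (epimer mixture at the C–Br carbon) | BrC1CC2=C(C)C(=O)CC[C@]2(C)CC1=O
F5 | step 6 | methyl 2-(dimethoxyphosphoryl)-2-[(4aR)-4a,8-dimethyl-3,7-dioxo-1,2,3,4,4a,5,6,7-octahydronaphthalen-2-yl]acetate | COC(=O)C(P(=O)(OC)OC)C1CC2=C(C)C(=O)CC[C@]2(C)CC1=O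
F6 | step 7 | 3-oxoeudesma-4,11(13)-dien-8β,12-olide (cis-fused α-methylene γ-lactone) | C=C1C(=O)O[C@@H]2C[C@@]3(C)CCC(=O)C(C)=C3C[C@H]12
F7 | step 7 | lithium 2-[(2R,3R,4aR)-3-hydroxy-4a,8-dimethyl-7-oxo-1,2,3,4,4a,5,6,7-octahydronaphthalen-2-yl]prop-2-enoate | [Li+].C=C(C(=O)[O-])[C@H]1CC2=C(C)C(=O)CC[C@]2(C)C[C@H]1O
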